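## The problem

Numbering follows the labdanes: C1–C10 for the decalin (ring A = C1–C5/C10, ring B = C5–C10), C17 and C20 for the methyls on C8 and C10, C18 and C19 for the 4α and 4β carbons, C11–C16 along the chain, C16 being the ring CH of the butenolide. Target 40 is a 25-carbon labdane-type sesterterpenoid: a trans-decalin whose C9 carries a nine-carbon chain ending in a 4-methylbutenolide. The decalin holds six stereocentres, two of them quaternary (C4 with 4α-CHO and 4β-CH3, C10 with a β-methyl), next to the equatorial 6α-hydroxyl, the tertiary 8α-hydroxyl and the 9β chain. The chain adds the (E)-C13=C14 alkene and the syn (15S,16S) hydroxy-lactone pair. Only C10 cannot be corrected once made. C5 and C9 lie next to carbonyl groups in the intermediates and can relax to the trans-fused, 9β arrangement. C8 is controllable because the axial C10 methyl screens the β-face of a Δ7-6-ketone, whereas C6 needs the equatorial alcohol that hydride reagents, pushed to the α-face by the axial groups on C4, C8 and C10, do not give. C4 is the subtle centre: its two one-carbon arms differ only in oxidation level, and the 6α-oxygen, which can reach the 4α arm but not the 4β arm, is the one element that tells them apart; C15 and C16 are too far from the core and need reagent control. The fragile functions are the 18-aldehyde beside the 6-hydroxyl (hemiacetal formation, over-oxidation), the tertiary 8-hydroxyl whenever a carbonyl sits at C6 or C11 (dehydration, retro-aldol), the allylic C15 alcohol and the butenolide, which tolerates neither hydride nor base. The enabling feature is ring B: oxygen on C6 and C8, C11 on C9 and a quaternary C10 are the imprint of a C5=C6(OSi)–C7=C8 silyloxydiene added to a C9=C10 enoyl unit, and because the C4 arms are equivalent until C6 is oxygenated, a malonate can serve as an achiral tether between diene and dienophile.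

## Retrosynthesis

**40 from 38 (no skeletal bond cut).** The last operation should only unmask. The 18-aldehyde and the 6α-hydroxyl are carried together as the cyclic methyl acetal in 38. A late oxidation of a C18 alcohol was set aside because such a 1,4-diol runs on to the lactone, and a late reduction of an 18,6-lactone would not spare the butenolide. The forward step is a mild acid hydrolysis through hemiacetal 39.

**38 from 34 and 36 (C15–C16).** This cut removes the butenolide and both chain stereocentres at once, leaving enal 34 and silyloxyfuran 36, which is one step from commercial butenolide 35. A cut at C14–C15 would need a configurationally labile α-oxygenated aldehyde and several steps to build the lactone after the union. The forward vinylogous aldol must give the syn adduct with one absolute sense under catalyst control.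

**34 from 30 and 2 (C12–C13).** Olefination of a C13 ketone would give E/Z mixtures. Cutting the sp3–sp2 bond instead hands the alkene geometry to a small reagent, enol triflate 2 (from acetoacetate 1), and leaves vinyl decalin 30. The coupled ester 32 reaches 34 through allylic alcohol 33. The coupling must proceed with retention and tolerate the free tertiary alcohol and the acetal.

**30 from 24 (functional-group level at C4).** The 4β-methyl is traced to an ester and the acetal to a lactone: 30 comes from aldehyde 28, alcohol 27 and ester acetal 26, and these from lactone ester 24. The two arms are thus told apart in one event (lactonisation) and then handled by chemoselective reductions. The forward sequence asks for partial reduction of a γ-lactone in the presence of a hindered axial ester.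

**24 from 22, 21 and 20 (C6–O, C8–O, lactone C–O).** Lactone 24 opens to hydroxy ketone 22 (through diol 23), and 22 is the reductive opening product of epoxy ketone 21, made from enone 20. This is preferred to hydration of an isolated C8 alkene because the enone is what the cycloadduct offers and the C10 methyl fixes the face of epoxidation. Enone 20 has no oxygen stereocentre and an achiral C4. The forward steps need α-face epoxidation and an electron-transfer reduction that gives the equatorial C6 alcohol.

**20 from 19, and 19 from 16 (C11 handle).** Enone 20 is the dehydrogenation product of silyl enol ether 19, whose vinyl group derives from the acyl group of 16 through alcohol 17 and aldehyde 18. The auxiliary is removed before the enone is made, because a C9 hydrogen that is α to an imide and γ to an enone would not survive base. The vinyl group is the resting form of C11 because it needs no protecting group and is inert to every redox step up to 30.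

**16 from 15 (C5–C10 and C8–C9, both rings).** This cut opens rings A and B together and gives triene 15, whose only stereocentre is that of the auxiliary. Annulation onto a preformed ring would need a separate enantioselective entry to quaternary C10. Here C10 is set by the auxiliary and C5, C8 and C9 by the geometry of the addition. The forward reaction must join a β,β-disubstituted enoyl imide to a diene terminus that sits next to a quaternary carbon.

**15 from simple pieces.** Triene 15 is the silyl enol ether of enone imide 14, assembled from acid 11 and oxazolidinone 12. Acid 11 comes from tert-butyl ester 10, and 10 from Weinreb amide 7 and bromopropene 8. Amide 7 arises from 5 and triflate 2 by the same sp3–sp2 coupling used later, which fixes the (E)-geometry of the dienophile, and 5 from allylmalonate 3 and bromoacetamide 4.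

## Roads not taken

Alternative 1: The chain is cut at C14–C15 and at the C13–methyl bond. Core alkyne A1 would undergo Cp2ZrCl2-catalysed syn-addition of AlMe3, and the (E)-alkenylalane, after transmetalation with ZnCl2, would add to α-alkoxy aldehyde A2 to give allylic alcohol A3. Merits: the alkene geometry comes from the carbometalation, the union is convergent, and C16 is fixed in A2 before coupling, so only C15 must be induced (chelation control for the syn isomer). Weak points: A2 has its stereocentre between a formyl and an isopropenyl group and is prone to racemisation and to isomerisation into conjugation. Excess AlMe3 is a Lewis acid toward the C18 acetal of A1. After the union the lactone still has to be made (ether cleavage, acryloylation, ring-closing metathesis with the second-generation Grubbs catalyst, deprotection). The road also says nothing about how the decalin of A1 is obtained. Comparison: the control of C16 is more secure than in the chosen plan, where C15 and C16 arise together in one catalyst-controlled step. The chosen plan sets against this an endgame shorter by about four operations, no organoaluminium near the acetal, and a defined construction of the core. The two are compatible in principle, since this union is an endgame only.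

Alternative 2: Ring A is cut at C1–C10 and C4–C5 and ring B is bought as 2,6-dimethyl-1,4-benzoquinone A4. A Lewis-acid-catalysed endo Diels–Alder reaction with silyloxymethyl diene A5 would give cis-fused enedione A6. Merits: one intermolecular step from cheap components creates both quaternary carbons, and the C4 arms arrive already different (methyl and CH2OSi), which costs the chosen plan steps 15–19. Enantioselective quinone cycloadditions with chiral Lewis acids are known. Weak points: the reacting terminus of A5 necessarily carries an inside substituent, which disfavours the s-cis diene. The adduct is cis-fused and needs epimerisation at C5. C9 is a ketone flanked by quaternary C10, so the C9–C11 bond, removal of the C9 oxygen and the 9α-hydrogen all remain to be solved. Ring A has a surplus alkene, and C18 must be oxidised late beside the 6-hydroxyl. Comparison: this road is clearly shorter to a decalin and better at C4. The chosen plan sets against it that its cycloadduct already has the C9–C11 bond in the right configuration, the trans fusion and C10 under auxiliary control, so less remains to be done on ring B.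

Alternative 3: No skeletal bond is cut. The decalin is taken from larixol A7 and the cut is the O–C18 bond. The 6α-alcohol A8 (chain trimmed to the ketal, C8 alcohol silylated) would be converted by PhI(OAc)2 and I2 under light into the hypoiodite. Its alkoxyl radical abstracts hydrogen from the 4α-methyl and the iodide closes to tetrahydrofuran A9. Merits: C5, C9, C10 and the 6α-oxygen come from the chiral pool, the C6 problem does not arise, and the same 6α/4α proximity used in the chosen plan differentiates C4 in one step. Weak points: β-scission of the alkoxyl radical competes. The ether must then be oxidised at C18 to the lactone level beside a silyl ether and a ketal. The chain has to be degraded and rebuilt from a methyl ketone, where the C13=C14 geometry is again an olefination problem. The starting terpene is of limited supply and gives one enantiomeric series. Comparison: for the oxygenated decalin this road is shorter and stereochemically safer than the chosen plan. The chosen plan offers independence from a natural source, access to either enantiomer and to C4 or C8 analogues, and a stereospecific coupling for the chain alkene.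

Key step: step 8

Remark on the chemistry (assumption): 40 is taken to exist as the open 6α-hydroxy 18-aldehyde that is drawn. Its cyclic hemiacetal 39, whose five-membered ring would be trans-fused to both carbocycles, is assumed to open as it forms.

## Steps

Step 1
Reactants: 1 tert-butyl 3-oxobutanoate
Product: 2 tert-butyl (E)-3-(trifluoromethylsulfonyloxy)but-2-enoate
Conditions: Tf2O, aq. Me4NOH, hexanes, 5 °C to rt
Reagents that add atoms: trifluoromethanesulfonic anhydride O=S(=O)(OS(=O)(=O)C(F)(F)F)C(F)(F)F
Why: O-Sulfonylation of the acetoacetate enolate; with the non-coordinating tetramethylammonium counter-ion the enolate avoids the chelated U-shape, so the triflate should end up trans to the ester (E), the geometry needed for both later couplings.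

Step 2
Reactants: 3 dimethyl 2-allylmalonate; 4 2-bromo-N-methoxy-N-methylacetamide
Product: 5 dimethyl 2-allyl-2-[2-(methoxy(methyl)amino)-2-oxoethyl]malonate
Conditions: NaH, THF/DMF, 0 °C to rt
Reagents that add atoms: none
Why: SN2 alkylation of a malonate enolate by an α-halo amide; only one acidic hydrogen is present, so quaternary C4 forms without over-alkylation.

Step 3
Reactants: 5 dimethyl 2-allyl-2-[2-(methoxy(methyl)amino)-2-oxoethyl]malonate; 2 tert-butyl (E)-3-(trifluoromethylsulfonyloxy)but-2-enoate
Product: 7 dimethyl 2-[(E)-6-tert-butoxy-4-methyl-6-oxohex-4-en-1-yl]-2-[2-(methoxy(methyl)amino)-2-oxoethyl]malonate, via alkylborane 6 (not isolated)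
Conditions: 9-BBN, THF, 0 °C to rt; then 2, Pd(dppf)Cl2 (5 mol%), aq. K3PO4, DMF, rt to 50 °C
Reagents that add atoms: none
Why: Anti-Markovnikov hydroboration of the terminal alkene followed by B-alkyl Suzuki–Miyaura coupling with the enol triflate, which proceeds with retention and fixes the (E)-C9=C10 geometry; esters and the Weinreb amide are inert to 9-BBN and to the mild base.

Step 4
Reactants: 7 dimethyl 2-[(E)-6-tert-butoxy-4-methyl-6-oxohex-4-en-1-yl]-2-[2-(methoxy(methyl)amino)-2-oxoethyl]malonate; 8 (E)-1-bromoprop-1-ene
Product: 10 dimethyl 2-[(E)-6-tert-butoxy-4-methyl-6-oxohex-4-en-1-yl]-2-[(E)-2-oxopent-3-en-1-yl]malonate, via (E)-prop-1-enylmagnesium bromide 9 (not isolated)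
Conditions: 8, Mg, THF, rt; then 7, THF, −20 to 0 °C; aq. NH4Cl
Reagents that add atoms: none
Why: Alkenyl Grignard addition to the Weinreb amide stops at the chelated tetrahedral intermediate and releases the enone only on work-up; the hindered malonate esters and the β,β-disubstituted tert-butyl enoate are far less electrophilic, and any (Z)-enone should equilibrate to the (E)-isomer.

Step 5
Reactants: 10 dimethyl 2-[(E)-6-tert-butoxy-4-methyl-6-oxohex-4-en-1-yl]-2-[(E)-2-oxopent-3-en-1-yl]malonate
Product: 11 (2E,10E)-7,7-bis(methoxycarbonyl)-3-methyl-9-oxododeca-2,10-dienoic acid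
Conditions: CF3CO2H, CH2Cl2, 0 °C to rt
Reagents that add atoms: none
Why: Acidolysis of the tert-butyl ester by loss of isobutene leaves the methyl esters and the enone untouched and frees the one carboxyl group that is to carry the auxiliary.

Step 6
Reactants: 11 (2E,10E)-7,7-bis(methoxycarbonyl)-3-methyl-9-oxododeca-2,10-dienoic acid; 12 (S)-4-benzyloxazolidin-2-one
Product: 14 dimethyl 2-{(E)-6-[(S)-4-benzyl-2-oxooxazolidin-3-yl]-4-methyl-6-oxohex-4-en-1-yl}-2-[(E)-2-oxopent-3-en-1-yl]malonate, via mixed pivalic anhydride 13 (not isolated)
Conditions: t-BuCOCl, Et3N, THF, −20 °C; then 12, LiCl, −20 °C to rt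
Reagents that add atoms: none
Why: N-Acylation of the oxazolidinone through the mixed pivalic anhydride under LiCl/Et3N activation needs no strong base, so the enolisable enone and the alkene geometry are preserved; attack occurs at the less hindered enoyl carbonyl.

Step 7
Reactants: 14 dimethyl 2-{(E)-6-[(S)-4-benzyl-2-oxooxazolidin-3-yl]-4-methyl-6-oxohex-4-en-1-yl}-2-[(E)-2-oxopent-3-en-1-yl]malonate
Product: 15 dimethyl 2-{(E)-6-[(S)-4-benzyl-2-oxooxazolidin-3-yl]-4-methyl-6-oxohex-4-en-1-yl}-2-[(1Z,3E)-2-(tert-butyldimethylsilyloxy)penta-1,3-dien-1-yl]malonate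
Conditions: TBSOTf, Et3N, CH2Cl2, −78 to 0 °C
Reagents that add atoms: tert-butyldimethylsilyl trifluoromethanesulfonate CC(C)(C)[Si](C)(C)OS(=O)(=O)C(F)(F)F
Why: Soft enolisation of the enone on the α′ side (C5) gives the cross-conjugated 2-silyloxydiene; the bulky C4 group should sit cis to oxygen (Z), the geometry that allows the s-cis diene, and the enoyl imide has no α-hydrogen to compete.

Step 8
Reactants: 15 dimethyl 2-{(E)-6-[(S)-4-benzyl-2-oxooxazolidin-3-yl]-4-methyl-6-oxohex-4-en-1-yl}-2-[(1Z,3E)-2-(tert-butyldimethylsilyloxy)penta-1,3-dien-1-yl]malonate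
Product: 16 trans-fused Δ6-octalin cycloadduct: dimethyl 9β-[(S)-4-benzyl-2-oxooxazolidine-3-carbonyl]-6-(tert-butyldimethylsilyloxy)-8β,10β-dimethyl-5α,8α,9α-H-octal-6-ene-4,4-dicarboxylate (labdane numbering)
Conditions: Me2AlCl (2.5 equiv), CH2Cl2, −30 to 0 °C
Reagents that add atoms: none
Why: Proposed new method: Me2AlCl gives up chloride to a second equivalent and forms the cationic bidentate aluminium chelate of the s-cis enoyl imide, which makes C10 electrophilic enough for the electron-rich C5 terminus of the 2-silyloxydiene to attack, either in a concerted asynchronous [4+2] addition or as a Mukaiyama–Michael addition followed by collapse of the aluminium imide enolate onto C8 of the silyloxyallyl cation; the closest known reactions are the dialkylaluminium-chloride-promoted intramolecular Diels–Alder reaction of (E)-β-monosubstituted trienimides and Lewis-acid cycloadditions of 2-silyloxydienes with β,β-disubstituted enones, and the untested element is a β,β-disubstituted enoyl imide that must create quaternary C10 next to quaternary C4. Ring A closes as the tether ring (six-membered, exo with respect to C9=C10 in the stepwise picture) and ring B as the new cyclohexene (endo closure of C9 onto C8), leaving the C6=C7 silyl enol ether. C10 is set by the auxiliary: in the chelate the benzyl group covers one face of C9=C10 and the diene adds to the other, which for the (S)-auxiliary is the face that leads to the 10β-methyl. C9 follows from the (E)-geometry of the dienophile (carbonyl cis to the C10 methyl, suprafacial addition), C5 from the imide-endo arrangement with a chair-like tether that gives the trans fusion, and C8 from the (E)-propenyl terminus. The step needs π-facial selectivity and C5-to-C10 regiochemistry; the first rests on the chelated auxiliary, the second is enforced by the four-atom tether and by matched polarity. The geminal diester favours the reactive fold (Thorpe–Ingold effect), and errors at C5 or C8 are tolerable because C5 is epimerisable at the later ketone stage and C8 is flattened in step 12.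

Step 9
Reactants: 16 cycloadduct imide
Product: 17 dimethyl 6-(tert-butyldimethylsilyloxy)-9β-(hydroxymethyl)-8β,10β-dimethyl-5α,8α,9α-H-octal-6-ene-4,4-dicarboxylate
Conditions: LiBH4, MeOH (1 equiv), Et2O, 0 °C
Reagents that add atoms: none
Why: Reductive removal of the auxiliary: the imide carbonyl is the most electrophilic acyl group and is reduced to the primary alcohol, while the neopentyl malonate esters and the silyl enol ether should survive at 0 °C; the auxiliary is recovered.

Step 10
Reactants: 17 primary alcohol
Product: 18 dimethyl 6-(tert-butyldimethylsilyloxy)-9β-formyl-8β,10β-dimethyl-5α,8α,9α-H-octal-6-ene-4,4-dicarboxylate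
Conditions: n-Pr4N[RuO4] (5 mol%), N-methylmorpholine N-oxide, 4 Å MS, CH2Cl2, rt
Reagents that add atoms: none
Why: Ley–Griffith oxidation is neutral, so the silyl enol ether is not hydrolysed and the C9 stereocentre next to the new aldehyde is not epimerised.

Step 11
Reactants: 18 aldehyde
Product: 19 dimethyl 6-(tert-butyldimethylsilyloxy)-8β,10β-dimethyl-9β-vinyl-5α,8α,9α-H-octal-6-ene-4,4-dicarboxylate
Conditions: Ph3PCH3Br, KN(SiMe3)2, THF, −78 to 0 °C
Reagents that add atoms: methyltriphenylphosphonium bromide C[P+](c1ccccc1)(c1ccccc1)c1ccccc1.[Br-]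
Why: Wittig methylenation with the small salt-free ylide is fast even at a hindered aldehyde and leaves the esters alone; the vinyl group stores C11 and the future C12 in a form that is inert to the redox steps that follow.

Step 12
Reactants: 19 vinyl silyl enol ether
Product: 20 dimethyl 8,10β-dimethyl-6-oxo-9β-vinyl-5α,9α-H-octal-7-ene-4,4-dicarboxylate
Conditions: Pd(OAc)2 (1.2 equiv), MeCN, rt to 40 °C
Reagents that add atoms: none
Why: Saegusa–Ito oxidation: the palladium enolate formed at C7 on the open α-face eliminates the syn 8α-hydrogen to give the Δ7-6-ketone, which erases the C8 stereocentre that is no longer needed.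

Step 13
Reactants: 20 enone
Product: 21 dimethyl 7α,8α-epoxy-8β,10β-dimethyl-6-oxo-9β-vinyl-5α,9α-H-decalin-4,4-dicarboxylate
Conditions: 30% H2O2, aq. NaOH, MeOH, 0 °C
Reagents that add atoms: hydrogen peroxide OO
Why: Nucleophilic (Weitz–Scheffer) epoxidation of the enone; hydroperoxide adds to C8 from the α-face because the β-face is screened by the axial C10 methyl and the 9β-vinyl group, which places the C8–O bond α.

Step 14
Reactants: 21 epoxy ketone
Product: 22 dimethyl 8α-hydroxy-8β,10β-dimethyl-6-oxo-9β-vinyl-5α,9α-H-decalin-4,4-dicarboxylate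
Conditions: SmI2 (2.5 equiv), THF/MeOH, −90 °C
Reagents that add atoms: none
Why: Reductive opening of the α,β-epoxy ketone: the ketyl expels the C7–O bond and the samarium enolate is protonated, so oxygen remains only on C8 with its configuration unchanged (8α-OH, 8β-CH3).

Step 15
Reactants: 22 β-hydroxy ketone
Product: 24 methyl 8α-hydroxy-8β,10β-dimethyl-9β-vinyl-5α,9α-H-decalin-18,6α-olide-4β-carboxylate (γ-lactone from the 4α-carboxyl to the 6α-oxygen), via 6α-hydroxy diester 23 (not isolated)
Conditions: SmI2 (2.5 equiv), H2O, Et3N, THF, 0 °C; then PPTS, PhMe, 60 °C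
Reagents that add atoms: none
Why: Single-electron reduction of the C6 ketone passes through ketyl and organosamarium species that settle with the bulky oxygen–samarium group equatorial, so the 6α-alcohol is expected where hydride would give 6β. The 6α-oxygen can reach only the peri-related 4α-ester, and loss of methanol gives the γ-lactone that makes C4 a defined stereocentre.

Step 16
Reactants: 24 lactone ester
Product: 26 methyl 6α,18-epoxy-8α-hydroxy-18-methoxy-8β,10β-dimethyl-9β-vinyl-5α,9α-H-decalin-4β-carboxylate (cyclic methyl acetal; both C18 epimers), via lactol 25 (not isolated)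
Conditions: i-Bu2AlH (2.2 equiv), CH2Cl2, −78 °C; aq. potassium sodium tartrate; then MeOH, PPTS, rt
Reagents that add atoms: methanol CO
Why: The strained γ-lactone should be reduced to the aluminium lactolate faster than the axial neopentyl methyl ester reacts, and the crude lactol is fixed by acid-catalysed acetalisation as the cyclic methyl acetal, which masks both the C18 aldehyde and the 6-hydroxyl; the configuration at C18 is of no consequence.

Step 17
Reactants: 26 ester acetal
Product: 27 6α,18-epoxy-4β-(hydroxymethyl)-18-methoxy-8β,10β-dimethyl-9β-vinyl-5α,9α-H-decalin-8α-ol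
Conditions: LiAlH4, THF, 0 to 50 °C
Reagents that add atoms: none
Why: Hydride reduction of the remaining hindered ester to the 4β-hydroxymethyl group; acetal, alkene and tertiary alcohol are inert.

Step 18
Reactants: 27 primary alcohol
Product: 28 6α,18-epoxy-8α-hydroxy-18-methoxy-8β,10β-dimethyl-9β-vinyl-5α,9α-H-decalin-4β-carbaldehyde
Conditions: Dess–Martin periodinane, NaHCO3, CH2Cl2, rt
Reagents that add atoms: none
Why: Dess–Martin oxidation of the only primary alcohol; the buffer protects the acetal, and the aldehyde cannot enolise because C4 is quaternary.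

Step 19
Reactants: 28 aldehyde
Product: 30 6α,18-epoxy-18-methoxy-4β,8β,10β-trimethyl-9β-vinyl-5α,9α-H-decalin-8α-ol, via hydrazone 29 (not isolated)
Conditions: N2H4·H2O, KOH, diethylene glycol, 130 then 200 °C
Reagents that add atoms: none
Why: Wolff–Kishner reduction (Huang–Minlon procedure), the classical way to turn an axial C4 formyl group into methyl; the acetal, the tertiary alcohol and the isolated vinyl group are stable to hot base.

Step 20
Reactants: 30 vinyl decalin; 2 tert-butyl (E)-3-(trifluoromethylsulfonyloxy)but-2-enoate
Product: 32 tert-butyl (E)-5-[6α,18-epoxy-8α-hydroxy-18-methoxy-4β,8β,10β-trimethyl-5α,9α-H-decalin-9β-yl]-3-methylpent-2-enoate, via alkylborane 31 (not isolated)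
Conditions: 9-BBN (excess), THF, rt to 40 °C; then 2, Pd(dppf)Cl2 (5 mol%), aq. K3PO4, DMF, rt to 50 °C
Reagents that add atoms: none
Why: Hydroboration puts boron on C12, and the B-alkyl Suzuki–Miyaura coupling with the (E)-enol triflate forms C12–C13 with retention, so the trisubstituted C13=C14 alkene is obtained as the (E)-isomer without olefination of a ketone.

Step 21
Reactants: 32 tert-butyl enoate
Product: 33 (E)-5-[6α,18-epoxy-8α-hydroxy-18-methoxy-4β,8β,10β-trimethyl-5α,9α-H-decalin-9β-yl]-3-methylpent-2-en-1-ol
Conditions: i-Bu2AlH (4 equiv), CH2Cl2, −78 to 0 °C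
Reagents that add atoms: none
Why: 1,2-Reduction of the enoate to the allylic alcohol; the cyclic acetal is not cleaved by i-Bu2AlH at or below 0 °C.

Step 22
Reactants: 33 allylic alcohol
Product: 34 (E)-5-[6α,18-epoxy-8α-hydroxy-18-methoxy-4β,8β,10β-trimethyl-5α,9α-H-decalin-9β-yl]-3-methylpent-2-enal
Conditions: MnO2, CH2Cl2, rt
Reagents that add atoms: none
Why: Selective oxidation of the allylic alcohol to the (E)-enal; the tertiary alcohol and the acetal are not oxidised.

Step 23
Reactants: 35 4-methylfuran-2(5H)-one
Product: 36 4-methyl-2-(trimethylsilyloxy)furan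
Conditions: Me3SiOTf, Et3N, Et2O, 0 °C
Reagents that add atoms: trimethylsilyl trifluoromethanesulfonate C[Si](C)(C)OS(=O)(=O)C(F)(F)F
Why: γ-Deprotonation and O-silylation of the butenolide give the aromatic 2-silyloxyfuran, the dienolate equivalent of the lactone.

Step 24
Reactants: 34 enal; 36 4-methyl-2-(trimethylsilyloxy)furan
Product: 38 (15S,16S)-15-hydroxy butenolide with the 6α,18-methyl acetal (target skeleton with C18 still masked), via trimethylsilyl ether 37 (not isolated)
Conditions: Ti(OiPr)4, (R)-BINOL (20 mol%), Et2O, −20 °C; then citric acid, MeOH, rt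
Reagents that add atoms: none
Why: Catalytic asymmetric vinylogous Mukaiyama aldol: the furan attacks the titanium-bound enal through its C5 in an open transition state that favours the syn (threo) adduct, while the BINOL ligand selects the aldehyde face, the remote core exerting no bias. The ligand enantiomer is chosen to give (15S,16S) and would be exchanged for its antipode if the opposite sense were found; the silyl ether from silyl transfer is cleaved in acidic methanol, in which the methyl acetal is unchanged.

Step 25
Reactants: 38 hydroxy butenolide acetal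
Product: 40 CNP0112578.1, via lactol 39 (not isolated)
Conditions: AcOH/THF/H2O (3:1:1), 40 °C
Reagents that add atoms: water O
Why: Mild acid hydrolysis of the furanoside-type methyl acetal gives the hemiacetal, which opens to the 6α-hydroxy 18-aldehyde; the conditions are too weak to ionise the C15 allylic alcohol (deactivated by the adjacent lactone oxygen) or to dehydrate the tertiary alcohol.

## Compound list

1 | tert-butyl 3-oxobutanoate | CC(=O)CC(=O)OC(C)(C)C | starting material
2 | tert-butyl (E)-3-(trifluoromethylsulfonyloxy)but-2-enoate | C/C(=C\C(=O)OC(C)(C)C)OS(=O)(=O)C(F)(F)F | intermediate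
3 | dimethyl 2-allylmalonate | C=CCC(C(=O)OC)C(=O)OC | starting material
4 | 2-bromo-N-methoxy-N-methylacetamide | CON(C)C(=O)CBr | starting material
5 | dimethyl 2-allyl-2-[2-(methoxy(methyl)amino)-2-oxoethyl]malonate | C=CCC(CC(=O)N(C)OC)(C(=O)OC)C(=O)OC | intermediate
6 | dimethyl 2-[3-(9-borabicyclo[3.3.1]nonan-9-yl)propyl]-2-[2-(methoxy(methyl)amino)-2-oxoethyl]malonate (formed in situ) | CON(C)C(=O)CC(CCCB1C2CCCC1CCC2)(C(=O)OC)C(=O)OC | intermediate
7 | dimethyl 2-[(E)-6-tert-butoxy-4-methyl-6-oxohex-4-en-1-yl]-2-[2-(methoxy(methyl)amino)-2-oxoethyl]malonate | CON(C)C(=O)CC(CCC/C(C)=C/C(=O)OC(C)(C)C)(C(=O)OC)C(=O)OC | intermediate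
8 | (E)-1-bromoprop-1-ene | C/C=C/Br | starting material
9 | (E)-prop-1-enylmagnesium bromide (formed in situ) | C/C=C/[Mg]Br | intermediate
10 | dimethyl 2-[(E)-6-tert-butoxy-4-methyl-6-oxohex-4-en-1-yl]-2-[(E)-2-oxopent-3-en-1-yl]malonate | C/C=C/C(=O)CC(CCC/C(C)=C/C(=O)OC(C)(C)C)(C(=O)OC)C(=O)OC | intermediate
11 | (2E,10E)-7,7-bis(methoxycarbonyl)-3-methyl-9-oxododeca-2,10-dienoic acid | C/C=C/C(=O)CC(CCC/C(C)=C/C(=O)O)(C(=O)OC)C(=O)OC | intermediate
12 | (S)-4-benzyloxazolidin-2-one | O=C1OC[C@H](Cc2ccccc2)N1 | starting material
13 | mixed anhydride of 11 with pivalic acid (formed in situ) | C/C=C/C(=O)CC(CCC/C(C)=C/C(=O)OC(=O)C(C)(C)C)(C(=O)OC)C(=O)OC | intermediate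
14 | dimethyl 2-{(E)-6-[(S)-4-benzyl-2-oxooxazolidin-3-yl]-4-methyl-6-oxohex-4-en-1-yl}-2-[(E)-2-oxopent-3-en-1-yl]malonate | C/C=C/C(=O)CC(CCC/C(C)=C/C(=O)N1C(=O)OC[C@@H]1Cc1ccccc1)(C(=O)OC)C(=O)OC | intermediate
15 | dimethyl 2-{(E)-6-[(S)-4-benzyl-2-oxooxazolidin-3-yl]-4-methyl-6-oxohex-4-en-1-yl}-2-[(1Z,3E)-2-(tert-butyldimethylsilyloxy)penta-1,3-dien-1-yl]malonate | C/C=C/C(O[Si](C)(C)C(C)(C)C)=C/C(C(=O)OC)(C(=O)OC)CCC/C(C)=C/C(=O)N1C(=O)OC[C@@H]1Cc1ccccc1 | intermediate
16 | trans-fused Δ6-octalin cycloadduct: 4,4-bis(methoxycarbonyl), 6-OTBS, 8β-methyl, 9β-[(S)-4-benzyl-2-oxooxazolidine-3-carbonyl], 10β-methyl, 5α-H | O=C(N1C(=O)OC[C@@H]1Cc1ccccc1)[C@@H]1[C@@]2(C)CCCC(C(=O)OC)(C(=O)OC)[C@@H]2C(O[Si](C)(C)C(C)(C)C)=C[C@@H]1C | intermediate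
17 | 9β-hydroxymethyl analogue of 16 | OC[C@@H]1[C@@]2(C)CCCC(C(=O)OC)(C(=O)OC)[C@@H]2C(O[Si](C)(C)C(C)(C)C)=C[C@@H]1C | intermediate
18 | 9β-formyl analogue of 16 | O=C[C@@H]1[C@@]2(C)CCCC(C(=O)OC)(C(=O)OC)[C@@H]2C(O[Si](C)(C)C(C)(C)C)=C[C@@H]1C | intermediate
19 | 9β-vinyl silyl enol ether | C=C[C@@H]1[C@@]2(C)CCCC(C(=O)OC)(C(=O)OC)[C@@H]2C(O[Si](C)(C)C(C)(C)C)=C[C@@H]1C | intermediate
20 | 9β-vinyl Δ7-6-ketone (trans-fused, 10β-methyl) | C=C[C@@H]1[C@@]2(C)CCCC(C(=O)OC)(C(=O)OC)[C@@H]2C(=O)C=C1C | intermediate
21 | 7α,8α-epoxy 6-ketone | C=C[C@@H]1[C@@]2(C)CCCC(C(=O)OC)(C(=O)OC)[C@@H]2C(=O)[C@H]3O[C@@]13C | intermediate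
22 | 8α-hydroxy 6-ketone diester | C=C[C@@H]1[C@@]2(C)CCCC(C(=O)OC)(C(=O)OC)[C@@H]2C(=O)C[C@@]1(C)O | intermediate
23 | 6α,8α-dihydroxy diester (formed in situ) | C=C[C@@H]1[C@@]2(C)CCCC(C(=O)OC)(C(=O)OC)[C@@H]2[C@@H](O)C[C@@]1(C)O | intermediate
24 | 18,6α-lactone with 4β-methoxycarbonyl, 8α-OH, 9β-vinyl | C=C[C@@H]1[C@@]2(C)CCC[C@@]3(C(=O)OC)C(=O)O[C@H]([C@H]23)C[C@@]1(C)O | intermediate
25 | 6α,18-lactol with 4β-methoxycarbonyl (C18 epimers, formed in situ) | C=C[C@@H]1[C@@]2(C)CCC[C@@]3(C(=O)OC)C(O)O[C@H]([C@H]23)C[C@@]1(C)O | intermediate
26 | 6α,18-cyclic methyl acetal with 4β-methoxycarbonyl (C18 epimers) | C=C[C@@H]1[C@@]2(C)CCC[C@@]3(C(=O)OC)C(OC)O[C@H]([C@H]23)C[C@@]1(C)O | intermediate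
27 | cyclic methyl acetal with 4β-hydroxymethyl | C=C[C@@H]1[C@@]2(C)CCC[C@@]3(CO)C(OC)O[C@H]([C@H]23)C[C@@]1(C)O | intermediate
28 | cyclic methyl acetal with 4β-formyl | C=C[C@@H]1[C@@]2(C)CCC[C@@]3(C=O)C(OC)O[C@H]([C@H]23)C[C@@]1(C)O | intermediate
29 | hydrazone of 28 (formed in situ) | C=C[C@@H]1[C@@]2(C)CCC[C@@]3(C=NN)C(OC)O[C@H]([C@H]23)C[C@@]1(C)O | intermediate
30 | cyclic methyl acetal with 4β-methyl, 8α-OH, 9β-vinyl | C=C[C@@H]1[C@@]2(C)CCC[C@@]3(C)C(OC)O[C@H]([C@H]23)C[C@@]1(C)O | intermediate
31 | C12 B-alkyl-9-BBN adduct of 30 (formed in situ) | C(CB4C5CCCC4CCC5)[C@@H]1[C@@]2(C)CCC[C@@]3(C)C(OC)O[C@H]([C@H]23)C[C@@]1(C)O | intermediate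
32 | tert-butyl (E)-enoate (C11–C15 chain on C9) | CC(C)(C)OC(=O)/C=C(\C)CC[C@@H]1[C@@]2(C)CCC[C@@]3(C)C(OC)O[C@H]([C@H]23)C[C@@]1(C)O | intermediate
33 | (E)-allylic alcohol (C15–OH) | OC/C=C(\C)CC[C@@H]1[C@@]2(C)CCC[C@@]3(C)C(OC)O[C@H]([C@H]23)C[C@@]1(C)O | intermediate
34 | (E)-enal (C15 aldehyde) | O=C/C=C(\C)CC[C@@H]1[C@@]2(C)CCC[C@@]3(C)C(OC)O[C@H]([C@H]23)C[C@@]1(C)O | intermediate
35 | 4-methylfuran-2(5H)-one | CC1=CC(=O)OC1 | starting material
36 | 4-methyl-2-(trimethylsilyloxy)furan | Cc1coc(O[Si](C)(C)C)c1 | intermediate
37 | (15S,16S)-15-trimethylsilyloxy butenolide acetal (formed in situ) | CC1=CC(=O)O[C@@H]1[C@@H](O[Si](C)(C)C)/C=C(\C)CC[C@@H]1[C@@]2(C)CCC[C@@]3(C)C(OC)O[C@H]([C@H]23)C[C@@]1(C)O | intermediate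
38 | (15S,16S)-15-hydroxy butenolide with 6α,18-cyclic methyl acetal | CC1=CC(=O)O[C@@H]1[C@@H](O)/C=C(\C)CC[C@@H]1[C@@]2(C)CCC[C@@]3(C)C(OC)O[C@H]([C@H]23)C[C@@]1(C)O | intermediate
39 | 6α,18-hemiacetal tautomer of the target (formed in situ) | CC1=CC(=O)O[C@@H]1[C@@H](O)/C=C(\C)CC[C@@H]1[C@@]2(C)CCC[C@@]3(C)C(O)O[C@H]([C@H]23)C[C@@]1(C)O | intermediate
40 | CNP0112578.1 | CC1=CC(=O)O[C@@H]1[C@@H](O)/C=C(\C)CC[C@@H]1[C@@]2(C)CCC[C@@](C)(C=O)[C@@H]2[C@@H](O)C[C@@]1(C)O | target

## Step count and least certain steps

Total: 25 steps. Longest linear sequence: 23 steps (from 3 through steps 2–22, 24 and 25). Steps 1 and 23 prepare reagents 2 and 36.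

**Step 8 (key step, proposed new method).** The most likely failure is that the C5–C10 bond does not form. The β,β-disubstituted enoyl imide is a weak acceptor, and the new quaternary centre is compressed against the C4 diester, so protodesilylation of the diene by the Lewis acid or arrest after the first addition can win. Facial selectivity could also erode if a non-chelated pathway takes over at higher temperature. Fallback: from 14, omitting 15, the kinetic C5 enolate is generated with LiN(SiMe3)2 in THF (−78 °C to rt) and allowed to undergo the anionic intramolecular double Michael annulation known for enone enolates with tethered unsaturated acyl acceptors. The enolate adds to C10 and the imide enolate so formed adds to C8, giving the bicyclic 6-ketone imide F1. Diastereomers would be separated at this stage, and C5 can be equilibrated through the ketone. Silylation of F1 toward C7 with TBSOTf/Et3N returns the route to 16.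

**Step 15.** The risk is poor facial control in the reduction at C6. A 6β-alkoxide would lactonise onto the 4β-ester and so reverse the assignment of the two C4 arms. Partial reduction of the esters by SmI2/H2O/amine and dehydration or retro-aldol cleavage of the β-hydroxy ketone under the amine are lesser risks. Fallback: from 20, both methyl esters are cleaved by SN2 demethylation (n-PrSLi, HMPA, rt) to the enone diacid F2, which is epoxidised as in step 13 to the epoxy diacid F3. Dissolving-metal reduction (Li, liquid NH3/THF, then MeOH and more Li) opens the epoxy ketone and reduces the ketone to the thermodynamically preferred equatorial alkoxide, the carboxylates being inert. Acidic work-up closes the lactone acid F4, and Me3SiCHN2 returns the route to 24.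

**Step 24.** The risk is insufficient enantiofacial or syn/anti selectivity, since the core gives no help. The catalyst may also be slowed by the free tertiary alcohol, and the β,β-disubstituted enal may react slowly. Fallback: from 34, a boron-mediated syn-glycolate aldol (Bu2BOTf, Et3N) with the (R)-oxazolidinone glycolate imide F5, made from (R)-4-benzyloxazolidin-2-one and (4-methoxybenzyloxy)acetyl chloride, gives the syn aldol adduct F6 under auxiliary control. Silylation (Et3SiOTf, 2,6-lutidine) gives the triethylsilyl ether F7, LiSEt removes the auxiliary to give the thioester F8, and Me2CuLi gives the methyl ketone F9. DDQ frees the α-hydroxy ketone F10, and (triphenylphosphoranylidene)ketene closes the butenolide silyl ether F11 by acylation and intramolecular Wittig reaction. Desilylation with PPTS in MeOH returns the route to 38.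

**Step 9.** The risk is loss of chemoselectivity. The acyl group on C9 is flanked by quaternary C10, so hydride may attack the malonate esters or the ring carbonyl of the auxiliary instead. Fallback: from 16, LiSEt (EtSH, n-BuLi, THF, 0 °C) cleaves the imide selectively to the thioester F12, and Fukuyama reduction (Et3SiH, palladium on carbon, acetone) gives the aldehyde directly, returning the route to 18 and omitting step 10.

## Further compounds

F1 | step 8 | bicyclic 6-ketone imide (trans-fused, 8β-methyl, 9β-acyl, 10β-methyl) | O=C(N1C(=O)OC[C@@H]1Cc1ccccc1)[C@@H]1[C@@]2(C)CCCC(C(=O)OC)(C(=O)OC)[C@@H]2C(=O)C[C@@H]1C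
F2 | step 15 | enone diacid | C=C[C@@H]1[C@@]2(C)CCCC(C(=O)O)(C(=O)O)[C@@H]2C(=O)C=C1C
F3 | step 15 | 7α,8α-epoxy ketone diacid | C=C[C@@H]1[C@@]2(C)CCCC(C(=O)O)(C(=O)O)[C@@H]2C(=O)[C@H]3O[C@@]13C
F4 | step 15 | 18,6α-lactone 4β-carboxylic acid | C=C[C@@H]1[C@@]2(C)CCC[C@@]3(C(=O)O)C(=O)O[C@H]([C@H]23)C[C@@]1(C)O
F5 | step 24 | (R)-4-benzyl-3-[2-(4-methoxybenzyloxy)acetyl]oxazolidin-2-one | COc1ccc(COCC(=O)N2C(=O)OC[C@H]2Cc2ccccc2)cc1
F6 | step 24 | syn-glycolate aldol adduct (15S-hydroxy, 16-OPMB imide) | O=C(N1C(=O)OC[C@H]1Cc1ccccc1)[C@H](OCc1ccc(OC)cc1)[C@@H](O)/C=C(\C)CC[C@@H]1[C@@]2(C)CCC[C@@]3(C)C(OC)O[C@H]([C@H]23)C[C@@]1(C)O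
F7 | step 24 | 15-triethylsilyl ether of the aldol adduct | O=C(N1C(=O)OC[C@H]1Cc1ccccc1)[C@H](OCc1ccc(OC)cc1)[C@@H](O[Si](CC)(CC)CC)/C=C(\C)CC[C@@H]1[C@@]2(C)CCC[C@@]3(C)C(OC)O[C@H]([C@H]23)C[C@@]1(C)O
F8 | step 24 | S-ethyl thioester | CCSC(=O)[C@H](OCc1ccc(OC)cc1)[C@@H](O[Si](CC)(CC)CC)/C=C(\C)CC[C@@H]1[C@@]2(C)CCC[C@@]3(C)C(OC)O[C@H]([C@H]23)C[C@@]1(C)O
F9 | step 24 | methyl ketone | CC(=O)[C@H](OCc1ccc(OC)cc1)[C@@H](O[Si](CC)(CC)CC)/C=C(\C)CC[C@@H]1[C@@]2(C)CCC[C@@]3(C)C(OC)O[C@H]([C@H]23)C[C@@]1(C)O
F10 | step 24 | α-hydroxy ketone | CC(=O)[C@H](O)[C@@H](O[Si](CC)(CC)CC)/C=C(\C)CC[C@@H]1[C@@]2(C)CCC[C@@]3(C)C(OC)O[C@H]([C@H]23)C[C@@]1(C)O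
F11 | step 24 | butenolide 15-triethylsilyl ether | CC1=CC(=O)O[C@@H]1[C@@H](O[Si](CC)(CC)CC)/C=C(\C)CC[C@@H]1[C@@]2(C)CCC[C@@]3(C)C(OC)O[C@H]([C@H]23)C[C@@]1(C)O
F12 | step 9 | S-ethyl thioester of the cycloadduct | CCSC(=O)[C@@H]1[C@@]2(C)CCCC(C(=O)OC)(C(=O)OC)[C@@H]2C(O[Si](C)(C)C(C)(C)C)=C[C@@H]1C
A1 | alternative 1 | core alkyne (C18 dimethyl acetal, 6- and 8-triethylsilyl ethers) | C#CCC[C@@H]1[C@@]2(C)CCC[C@@](C)(C(OC)OC)[C@@H]2[C@@H](O[Si](CC)(CC)CC)C[C@@]1(C)O[Si](CC)(CC)CC
A2 | alternative 1 | 2-(4-methoxybenzyloxy)-3-methylbut-3-enal | C=C(C)[C@H](OCc1ccc(OC)cc1)C=O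
A3 | alternative 1 | coupled (E)-allylic alcohol | C=C(C)[C@H](OCc1ccc(OC)cc1)[C@@H](O)/C=C(\C)CC[C@@H]1[C@@]2(C)CCC[C@@](C)(C(OC)OC)[C@@H]2[C@@H](O[Si](CC)(CC)CC)C[C@@]1(C)O[Si](CC)(CC)CC
A4 | alternative 2 | 2,6-dimethyl-1,4-benzoquinone | CC1=CC(=O)C=C(C)C1=O
A5 | alternative 2 | (E)-tert-butyldimethyl[(2-methylpenta-2,4-dien-1-yl)oxy]silane | C=C/C=C(\C)CO[Si](C)(C)C(C)(C)C
A6 | alternative 2 | cis-fused enedione adduct | O=C1[C@@]2(C)CC=C[C@@](C)(CO[Si](C)(C)C(C)(C)C)[C@H]2C(=O)C=C1C
A7 | alternative 3 | larixol | C=C[C@@](C)(O)CC[C@@H]1[C@@]2(C)CCCC(C)(C)[C@@H]2[C@@H](O)CC1=C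
A8 | alternative 3 | 6α-alcohol ketal with 8α-triethylsilyloxy group | CC1(OCCO1)CC[C@@H]1[C@@]2(C)CCCC(C)(C)[C@@H]2[C@@H](O)C[C@@]1(C)O[Si](CC)(CC)CC
A9 | alternative 3 | 6α,18-epoxy ether | CC1(OCCO1)CC[C@@H]1[C@@]2(C)CCC[C@@](C)(CO3)[C@@H]2[C@@H]3C[C@@]1(C)O[Si](CC)(CC)CC
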